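**Retrosynthetic overview**

1. Labels: ring A is the methoxy-dimethyl benzene ring, its carbons counted as ring A positions 1 to 6 (position 1 C–OMe, 2 C–H, 3 C–CH3, 4 C–C(=O), 5 C–O ether, 6 C–CH3); ring B is the hexasubstituted benzene ring (B1 C–O ether, B2 C–O ester, B3 C–CH2OH, B4 C–OH, B5 C–C(=O) lactone, B6 C–CH(OH)); ring C is the seven-membered dioxepinone; ring D is the five-membered lactol.
2. Feature: ring A position 4 carries the ring C carbonyl while positions 5 and 1 carry oxygen, so ring A is a 2,4-dioxygenated benzoate, the aromatised form of a cyclohexane-1,3-dione-4-carboxylate. Position 5 can therefore be made as the beta carbon of an enol triflate conjugated to the ring C ester instead of as a crowded aryl carbon.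
3. Disconnections, last first: ring D lactol stereocentre by carbonate-forming dynamic kinetic resolution of the racemic hydroxyphthalide (from an ortho-formyl allyl ester); ring A aromatisation by DDQ; the ring C ether bond from ring A position 5 to the B1 oxygen by phenoxide addition–elimination on the triflyloxy acrylate; the ester bond from the ring C carbonyl to the B2 oxygen by acylketene transfer.
4. Fragments: dihydro ring A from tert-butyl 3-oxopentanoate and ethyl crotonate (Michael–Claisen); ring B from benzene-1,2,4-triol by ortho-lithiation, bromination, bromine–lithium exchange and ortho-magnesiation.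
5. Ring order: carbocycle of ring A (step 1), ring B taken from the triol, ring C (step 14), aromatic ring A (step 15), ring D (step 16).

Key step: step 14

Remark 1: the lactol carbon of ring D epimerises through the open formyl acid under acid or base, so it is fixed as a carbonate and released under neutral conditions in the last step; the target must be kept neutral, cold and out of protic media.

Remark 2: compounds 3–5 and 18–23 are racemic at the sp3 carbons that become ring A (diastereomer and keto–enol mixtures where two such centres exist) and are written without descriptors; these centres are erased in steps 13 and 15.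

**Route**

Step 1
Reactants: 1 tert-butyl 3-oxopentanoate; 2 ethyl (E)-but-2-enoate
Product: 4 tert-butyl 3,6-dimethyl-2,4-dioxocyclohexane-1-carboxylate, via Michael adduct 3 (not isolated)
Conditions: KOtBu (1.1 equiv), t-BuOH, reflux; aq. HCl
Reagents that add atoms: none
Why: Michael addition of the keto ester carbanion to the crotonate followed by Claisen ring closure of the ethyl ketone enolate onto the ethyl ester gives the six-membered 1,3-dione, the annulation used for dihydroorsellinates; the sp3 centres form as an inconsequential mixture.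

Step 2
Reactants: 4 tert-butyl 3,6-dimethyl-2,4-dioxocyclohexane-1-carboxylate
Product: 5 tert-butyl 4-methoxy-3,6-dimethyl-2-oxocyclohex-3-ene-1-carboxylate
Conditions: HC(OMe)3, MeOH, TsOH·H2O (cat.), rt
Reagents that add atoms: trimethyl orthoformate, COC(OC)OC
Why: Acid-catalysed enol etherification (vinylogous ester formation) should occur at the less hindered C-4 carbonyl, and under equilibrating conditions the isomer that keeps the C-2 ketone as a chelated beta-keto ester should prevail.

Step 3
Reactants: 6 benzene-1,2,4-triol
Product: 7 1,2,4-tris(methoxymethoxy)benzene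
Conditions: MOMCl, iPr2NEt, CH2Cl2, 0 °C to rt, argon
Reagents that add atoms: chloromethyl methyl ether, COCCl
Why: O-alkylation of the three phenols with the alpha-chloro ether (Williamson-type acetal formation) under argon avoids autoxidation of the triol.

Step 4
Reactants: 7 1,2,4-tris(methoxymethoxy)benzene
Product: 9 2-[(benzyloxy)methyl]-1,3,4-tris(methoxymethoxy)benzene, via aryllithium 8 (not isolated)
Conditions: n-BuLi, THF, 0 °C; BnOCH2Cl, −78 °C to rt
Reagents that add atoms: benzyl chloromethyl ether, ClCOCc1ccccc1
Why: Directed ortho-metalation takes place at the only carbon flanked by two OMOM groups (future B3), and the aryllithium is alkylated by the alpha-chloro ether in an SN2 reaction.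

Step 5
Reactants: 9 2-[(benzyloxy)methyl]-1,3,4-tris(methoxymethoxy)benzene
Product: 10 3-[(benzyloxy)methyl]-1-bromo-2,4,5-tris(methoxymethoxy)benzene
Conditions: NBS, MeCN, 0 °C, dark
Reagents that add atoms: N-bromosuccinimide, O=C1CCC(=O)N1Br
Why: Electrophilic aromatic bromination should go to B5, ortho to one acetal oxygen and para to another, the site at which 3-alkyl-1,2,4-trialkoxybenzenes are normally substituted; exclusion of light suppresses benzylic bromination.

Step 6
Reactants: 10 3-[(benzyloxy)methyl]-1-bromo-2,4,5-tris(methoxymethoxy)benzene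
Product: 12 allyl 3-[(benzyloxy)methyl]-2,4,5-tris(methoxymethoxy)benzoate, via aryllithium 11 (not isolated)
Conditions: n-BuLi, THF, −78 °C; cannulated into ClCO2CH2CH=CH2 (3 equiv), −78 °C
Reagents that add atoms: allyl chloroformate, C=CCOC(Cl)=O
Why: Bromine–lithium exchange at −78 °C is faster than deprotonation of the benzyl ether, and inverse addition to excess chloroformate gives the ester by acylation without diaryl ketone formation.

Step 7
Reactants: 12 allyl 3-[(benzyloxy)methyl]-2,4,5-tris(methoxymethoxy)benzoate
Product: 13 allyl 3-[(benzyloxy)methyl]-2-hydroxy-4,5-bis(methoxymethoxy)benzoate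
Conditions: MgBr2·OEt2 (2 equiv), Et2O–toluene, 0 °C to rt; water
Reagents that add atoms: none
Why: Chelation-controlled Lewis acid acetal cleavage: magnesium bound between the ester carbonyl and the ortho acetal oxygen activates only the B4 MOM group (ortho-carbonyl effect), so the two catechol MOM groups should survive.

Step 8
Reactants: 13 allyl 3-[(benzyloxy)methyl]-2-hydroxy-4,5-bis(methoxymethoxy)benzoate
Product: 14 allyl 2-(benzyloxy)-3-[(benzyloxy)methyl]-4,5-bis(methoxymethoxy)benzoate
Conditions: BnBr, K2CO3, DMF, 40 °C
Reagents that add atoms: benzyl bromide, BrCc1ccccc1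
Why: Williamson etherification of the salicylate-type phenol.

Step 9
Reactants: 14 allyl 2-(benzyloxy)-3-[(benzyloxy)methyl]-4,5-bis(methoxymethoxy)benzoate
Product: 16 allyl 2-(benzyloxy)-3-[(benzyloxy)methyl]-6-formyl-4,5-bis(methoxymethoxy)benzoate, via arylmagnesium chloride 15 (not isolated)
Conditions: TMPMgCl·LiCl (1.5 equiv), THF, 0 °C to rt; DMF, 0 °C; aq. NH4Cl
Reagents that add atoms: N,N-dimethylformamide, CN(C)C=O
Why: Directed ortho-magnesiation at the only ring C–H, flanked by the ester and an OMOM group, uses an amide base that tolerates the ester and the benzyl ethers, and the aryl Grignard is formylated by DMF.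

Step 10
Reactants: 16 allyl 2-(benzyloxy)-3-[(benzyloxy)methyl]-6-formyl-4,5-bis(methoxymethoxy)benzoate
Product: 17 allyl 2-(benzyloxy)-3-[(benzyloxy)methyl]-6-formyl-4,5-dihydroxybenzoate
Conditions: 3 M HCl, THF, 40 °C
Reagents that add atoms: none
Why: Acid hydrolysis of the two MOM acetals frees the catechol, while the para formyl group disfavours ionisation of the B3 benzylic ether.

Step 11
Reactants: 5 tert-butyl 4-methoxy-3,6-dimethyl-2-oxocyclohex-3-ene-1-carboxylate; 17 allyl 2-(benzyloxy)-3-[(benzyloxy)methyl]-6-formyl-4,5-dihydroxybenzoate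
Product: 19 allyl 2-(benzyloxy)-3-[(benzyloxy)methyl]-6-formyl-5-hydroxy-4-[(4-methoxy-3,6-dimethyl-2-oxocyclohex-3-ene-1-carbonyl)oxy]benzoate, via acylketene 18 (not isolated)
Conditions: toluene, 110 °C, slow distillation of t-BuOH, argon
Reagents that add atoms: none
Why: Thermal loss of tert-butanol from the beta-keto ester gives the alpha-oxoketene, which should be captured by the free B2 hydroxyl and not by the formyl-chelated B1 hydroxyl (acylketene transesterification), the B2 ester with a hydrogen-bonded B1 phenol also being the thermodynamic isomer.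

Step 12
Reactants: 19 aryl beta-keto ester with free B1 phenol
Product: 20 allyl 2-(benzyloxy)-3-[(benzyloxy)methyl]-5-[(tert-butyldimethylsilyl)oxy]-6-formyl-4-[(4-methoxy-3,6-dimethyl-2-oxocyclohex-3-ene-1-carbonyl)oxy]benzoate
Conditions: TBSOTf (1.2 equiv), 2,6-lutidine, CH2Cl2, −78 to −40 °C; pH 5 buffer
Reagents that add atoms: tert-butyldimethylsilyl trifluoromethanesulfonate, CC(C)(C)[Si](C)(C)OS(=O)(=O)C(F)(F)F
Why: O-silylation of the neutral phenol by the silyl triflate with a hindered pyridine base generates no phenoxide and so allows no acyl shift, and any silyl enol ether of the keto ester is hydrolysed in the buffered work-up.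

Step 13
Reactants: 20 silyl-protected aryl beta-keto ester
Product: 21 allyl 2-(benzyloxy)-3-[(benzyloxy)methyl]-5-[(tert-butyldimethylsilyl)oxy]-6-formyl-4-[(4-methoxy-3,6-dimethyl-2-{[(trifluoromethyl)sulfonyl]oxy}cyclohexa-1,3-diene-1-carbonyl)oxy]benzoate
Conditions: Tf2O, iPr2NEt, CH2Cl2, −78 °C
Reagents that add atoms: trifluoromethanesulfonic anhydride, O=S(=O)(OS(=O)(=O)C(F)(F)F)C(F)(F)F
Why: Enol triflation of the beta-keto ester: only the C-2 ketone can be O-sulfonylated because the other carbonyl is already the methyl vinylogous ester, and loss of the acidic proton at ring A position 4 gives the conjugated triflyloxy acrylate without a free enolate that could take over the silyl group.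

Step 14
Reactants: 21 silyl-protected triflyloxy dienoate
Product: 23 allyl 8-(benzyloxy)-9-[(benzyloxy)methyl]-6-formyl-3-methoxy-1,4-dimethyl-11-oxo-1,2-dihydro-11H-dibenzo[b,e][1,4]dioxepine-7-carboxylate, via cesium phenoxide 22 (not isolated)
Conditions: CsF (3 equiv), DMF (0.01 M), 0 °C to rt
Reagents that add atoms: none
Why: Fluoride cleaves the aryl O–Si bond, and the cesium phenoxide 22 adds to ring A position 5, the beta carbon of the triflyloxy acrylate, to give an ester enolate that expels triflate (addition–elimination at a vinylic carbon). The closest known reaction type is the substitution of beta-sulfonyloxy and beta-triflyloxy alpha,beta-unsaturated esters by phenoxides. Ring C closes in a 7-endo-trig mode, because both carbons of the attacked double bond lie in the new ring. No stereocentre is formed, and the sp3 methyl-bearing carbon at ring A position 3 is untouched and stays racemic. The step needs attack of the B1 oxygen at ring A position 5 without a prior 1,2-shift of the acyl group from the B2 oxygen to the B1 oxygen and without attack at the triflate sulfur. The first is secured because the B1 phenoxide is the formyl-conjugated, less basic one, so the acyl group rests on the more basic B2 oxygen, and because the ester carbonyl is shielded by the methine at position 3 and the triflate at position 5; high dilution and a sparingly soluble fluoride limit oligomers and S–O cleavage.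

Step 15
Reactants: 23 dihydrodepsidone
Product: 24 allyl 8-(benzyloxy)-9-[(benzyloxy)methyl]-6-formyl-3-methoxy-1,4-dimethyl-11-oxo-11H-dibenzo[b,e][1,4]dioxepine-7-carboxylate
Conditions: DDQ (1.2 equiv), toluene, rt to 50 °C
Reagents that add atoms: none
Why: Dehydrogenative aromatisation by DDQ: hydride abstraction from the sp3 methine at ring A position 3 gives an arenium ion stabilised by both ring A oxygens, and proton loss from the methylene at position 2 forms ring A and erases the sp3 stereocentre.

Step 16
Reactants: 24 depsidone formyl allyl ester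
Product: 26 racemic ring D lactol (3-hydroxyphthalide form) with O-benzyl at B4 and benzyloxymethyl at B3, via formyl acid 25 (not isolated)
Conditions: Pd(PPh3)4 (5 mol %), PhNHMe, THF, rt
Reagents that add atoms: none
Why: Tsuji–Trost deallylation (zerovalent palladium ionises the allyl ester and N-methylaniline traps the allyl fragment without condensing with the aldehyde) frees the acid, which closes onto the ortho formyl group by ring–chain tautomerism to give the lactol as a racemate.

Step 17
Reactants: 26 racemic ring D lactol
Product: 27 (S)-configured benzyl carbonate of the ring D lactol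
Conditions: (BnOCO)2O, benzotetramisole (10 mol %, enantiomer chosen in a test run), iPr2NEt, toluene, −20 °C
Reagents that add atoms: dibenzyl dicarbonate, O=C(OCc1ccccc1)OC(=O)OCc1ccccc1
Why: Proposed new method: the chiral isothiourea is acylated by the dicarbonate to an N-benzyloxycarbonyl isothiouronium ion that should transfer the alkoxycarbonyl group faster to one lactol enantiomer while the amine base interconverts the enantiomers through the open formyl carboxylate, so that all material funnels into one carbonate whose configuration is set by the catalyst; the closest known reaction type is the acylative dynamic kinetic resolution of 3-hydroxyphthalides with carboxylic anhydrides under chiral Lewis base catalysis.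

Step 18
Reactants: 27 (S)-benzyl carbonate
Product: 29 target CNP0321962.1 with (R)-configured lactol carbon, via carbonic acid half ester 28 (not isolated)
Conditions: H2 (1 atm), Pd/C (10 wt %), EtOAc, rt, stopped at full conversion
Reagents that add atoms: none
Why: Hydrogenolysis cleaves the three unhindered PhCH2–O bonds, and the carbonic acid half ester loses CO2 to reveal the lactol hydroxyl without breaking any bond to the stereocentre, so the configuration is retained (the descriptor changes from S to R only through the priority rules) under neutral aprotic conditions.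

**Compound list**

1 | tert-butyl 3-oxopentanoate | CCC(=O)CC(=O)OC(C)(C)C | starting material
2 | ethyl (E)-but-2-enoate (ethyl crotonate) | C/C=C/C(=O)OCC | starting material
3 | 1-tert-butyl 5-ethyl 3-methyl-2-propanoylpentanedioate (Michael adduct, as potassium enolate in the flask) | CCC(=O)C(C(=O)OC(C)(C)C)C(C)CC(=O)OCC | intermediate
4 | tert-butyl 3,6-dimethyl-2,4-dioxocyclohexane-1-carboxylate (racemic mixture) | CC1CC(=O)C(C)C(=O)C1C(=O)OC(C)(C)C | intermediate
5 | tert-butyl 4-methoxy-3,6-dimethyl-2-oxocyclohex-3-ene-1-carboxylate (racemic mixture) | COC1=C(C)C(=O)C(C(=O)OC(C)(C)C)C(C)C1 | intermediate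
6 | benzene-1,2,4-triol | Oc1ccc(O)c(O)c1 | starting material
7 | 1,2,4-tris(methoxymethoxy)benzene | COCOc1ccc(OCOC)c(OCOC)c1 | intermediate
8 | 2,3,6-tris(methoxymethoxy)phenyllithium | [Li]c1c(OCOC)ccc(OCOC)c1OCOC | intermediate
9 | 2-[(benzyloxy)methyl]-1,3,4-tris(methoxymethoxy)benzene | COCOc1ccc(OCOC)c(OCOC)c1COCc1ccccc1 | intermediate
10 | 3-[(benzyloxy)methyl]-1-bromo-2,4,5-tris(methoxymethoxy)benzene | COCOc1c(Br)cc(OCOC)c(OCOC)c1COCc1ccccc1 | intermediate
11 | 3-[(benzyloxy)methyl]-2,4,5-tris(methoxymethoxy)phenyllithium | [Li]c1cc(OCOC)c(OCOC)c(COCc2ccccc2)c1OCOC | intermediate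
12 | allyl 3-[(benzyloxy)methyl]-2,4,5-tris(methoxymethoxy)benzoate | C=CCOC(=O)c1cc(OCOC)c(OCOC)c(COCc2ccccc2)c1OCOC | intermediate
13 | allyl 3-[(benzyloxy)methyl]-2-hydroxy-4,5-bis(methoxymethoxy)benzoate | C=CCOC(=O)c1cc(OCOC)c(OCOC)c(COCc2ccccc2)c1O | intermediate
14 | allyl 2-(benzyloxy)-3-[(benzyloxy)methyl]-4,5-bis(methoxymethoxy)benzoate | C=CCOC(=O)c1cc(OCOC)c(OCOC)c(COCc2ccccc2)c1OCc1ccccc1 | intermediate
15 | arylmagnesium chloride of 14, metalated at B6 | C=CCOC(=O)c1c([Mg]Cl)c(OCOC)c(OCOC)c(COCc2ccccc2)c1OCc1ccccc1 | intermediate
16 | allyl 2-(benzyloxy)-3-[(benzyloxy)methyl]-6-formyl-4,5-bis(methoxymethoxy)benzoate | C=CCOC(=O)c1c(C=O)c(OCOC)c(OCOC)c(COCc2ccccc2)c1OCc1ccccc1 | intermediate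
17 | allyl 2-(benzyloxy)-3-[(benzyloxy)methyl]-6-formyl-4,5-dihydroxybenzoate | C=CCOC(=O)c1c(C=O)c(O)c(O)c(COCc2ccccc2)c1OCc1ccccc1 | intermediate
18 | 3-methoxy-2,5-dimethyl-6-(oxomethylidene)cyclohex-2-en-1-one (acylketene, racemic) | COC1=C(C)C(=O)C(=C=O)C(C)C1 | intermediate
19 | allyl 2-(benzyloxy)-3-[(benzyloxy)methyl]-6-formyl-5-hydroxy-4-[(4-methoxy-3,6-dimethyl-2-oxocyclohex-3-ene-1-carbonyl)oxy]benzoate (racemic mixture) | COC1=C(C)C(=O)C(C(=O)Oc2c(O)c(C=O)c(C(=O)OCC=C)c(OCc3ccccc3)c2COCc2ccccc2)C(C)C1 | intermediate
20 | B1 O-TBS ether of 19 (racemic mixture) | COC1=C(C)C(=O)C(C(=O)Oc2c(O[Si](C)(C)C(C)(C)C)c(C=O)c(C(=O)OCC=C)c(OCc3ccccc3)c2COCc2ccccc2)C(C)C1 | intermediate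
21 | aryl ester of the methoxy cyclohexadienyl triflate, key-step precursor (racemic at the sp3 methyl-bearing carbon) | COC1=C(C)C(OS(=O)(=O)C(F)(F)F)=C(C(=O)Oc2c(O[Si](C)(C)C(C)(C)C)c(C=O)c(C(=O)OCC=C)c(OCc3ccccc3)c2COCc2ccccc2)C(C)C1 | intermediate
22 | cesium B1 phenoxide of 21 (racemic) | [Cs+].COC1=C(C)C(OS(=O)(=O)C(F)(F)F)=C(C(=O)Oc2c([O-])c(C=O)c(C(=O)OCC=C)c(OCc3ccccc3)c2COCc2ccccc2)C(C)C1 | intermediate
23 | 1,2-dihydrodepsidone with a 1-methoxycyclohexa-1,3-diene in place of ring A (racemic at the sp3 methyl-bearing carbon) | COC1=C(C)C2=C(C(=O)Oc3c(O2)c(C=O)c(C(=O)OCC=C)c(OCc4ccccc4)c3COCc3ccccc3)C(C)C1 | intermediate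
24 | allyl 8-(benzyloxy)-9-[(benzyloxy)methyl]-6-formyl-3-methoxy-1,4-dimethyl-11-oxo-11H-dibenzo[b,e][1,4]dioxepine-7-carboxylate | COc1cc(C)c2c(c1C)Oc1c(c(COCc3ccccc3)c(OCc3ccccc3)c(C(=O)OCC=C)c1C=O)OC2=O | intermediate
25 | free B5 carboxylic acid of 24 (open formyl acid) | COc1cc(C)c2c(c1C)Oc1c(c(COCc3ccccc3)c(OCc3ccccc3)c(C(=O)O)c1C=O)OC2=O | intermediate
26 | racemic ring D lactol, B4 O-benzyl, B3 benzyloxymethyl | COc1cc(C)c2c(c1C)Oc1c(c(COCc3ccccc3)c(OCc3ccccc3)c3c1C(O)OC3=O)OC2=O | intermediate
27 | (S)-benzyl carbonate of lactol 26 | COc1cc(C)c2c(c1C)Oc1c(c(COCc3ccccc3)c(OCc3ccccc3)c3c1[C@H](OC(=O)OCc1ccccc1)OC3=O)OC2=O | intermediate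
28 | debenzylated carbonic acid half ester of the lactol | COc1cc(C)c2c(c1C)Oc1c(c(CO)c(O)c3c1[C@H](OC(=O)O)OC3=O)OC2=O | intermediate
29 | CNP0321962.1, (R)-lactol | COc1cc(C)c2c(c1C)Oc1c(c(CO)c(O)c3c1[C@H](O)OC3=O)OC2=O | target

**Totals**

Total step count: 18. Longest linear sequence: 16 steps (6 to 29, steps 3–18).

**Steps most likely to fail**

Step 17 (labelled new method). The alkoxycarbonyl transfer may show little enantiodiscrimination, the uncatalysed transfer from the dicarbonate may outrun the catalysed one, or racemisation of the lactol may be too slow under the mild base. The fallback uses known chemistry and sets out from 26. Benzyl chloroformate and pyridine in CH2Cl2 at 0 °C give the racemic benzyl carbonate F1, a one-to-one mixture of 27 and its enantiomer, the (R)-benzyl carbonate F2. Preparative chromatography on a chiral stationary phase separates the two; the (S)-enantiomer is 27, where the route is rejoined, and F2 is set aside.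

Step 14 (key step). The acyl group may shift between the two neighbouring ring B oxygens before ring closure, so that the ring closes through the wrong oxygen; fluoride or phenoxide may attack the triflate sulfur and return the keto ester; or substitution may go between molecules. The fallback forms the ether first and the ester last, so no acyl group is present when the ether bond forms; it sets out from 5 and 16 and comes back at 24. Enol triflation of 5 with Tf2O and iPr2NEt gives the tert-butyl triflyloxy dienoate F3. Chelation-controlled cleavage of the MOM group ortho to the formyl group of 16 with MgBr2·OEt2 gives the B1 phenol F4, whose B2 oxygen stays capped. Cs2CO3 in DMF joins F4 and F3 by intermolecular addition–elimination to the aryl dienyl ether F5. DDQ aromatises ring A to the diaryl ether F6. Trifluoroacetic acid in CH2Cl2, followed by aqueous work-up, removes the tert-butyl ester and the MOM group to give the hydroxy acid F7. Lactonisation of F7 with 2-chloro-1-methylpyridinium iodide and Et3N under dilution, the classical closure of depsidones from 2-(2-hydroxyaryloxy)benzoic acids, gives 24.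

Step 11. Loss of tert-butanol may be slow and reversible at a temperature the catechol tolerates, the ketene may dimerise, or prolonged heating may degrade the aldehyde partner. The fallback replaces the donor by one that releases the ketene irreversibly; it sets out from 5 and comes back at 19. Acetone, trifluoroacetic anhydride and trifluoroacetic acid convert the tert-butyl keto ester into the fused 2,2-dimethyl-1,3-dioxin-4-one F8. Heating F8 with 17 in toluene expels acetone by retro-[4+2] fragmentation, and the same acylketene 18 is captured by the B2 hydroxyl to give 19.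

**Further compounds**

F1 | step 17 | racemic benzyl carbonate of lactol 26 | COc1cc(C)c2c(c1C)Oc1c(c(COCc3ccccc3)c(OCc3ccccc3)c3c1C(OC(=O)OCc1ccccc1)OC3=O)OC2=O
F2 | step 17 | (R)-benzyl carbonate, enantiomer of 27 | COc1cc(C)c2c(c1C)Oc1c(c(COCc3ccccc3)c(OCc3ccccc3)c3c1[C@@H](OC(=O)OCc1ccccc1)OC3=O)OC2=O
F3 | step 14 | tert-butyl 4-methoxy-3,6-dimethyl-2-{[(trifluoromethyl)sulfonyl]oxy}cyclohexa-1,3-diene-1-carboxylate (racemic) | COC1=C(C)C(OS(=O)(=O)C(F)(F)F)=C(C(=O)OC(C)(C)C)C(C)C1
F4 | step 14 | allyl 2-(benzyloxy)-3-[(benzyloxy)methyl]-6-formyl-5-hydroxy-4-(methoxymethoxy)benzoate | C=CCOC(=O)c1c(C=O)c(O)c(OCOC)c(COCc2ccccc2)c1OCc1ccccc1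
F5 | step 14 | aryl dienyl ether joining the ring A ether carbon to the B1 oxygen, tert-butyl ester on the neighbouring ring A carbon, MOM on the B2 oxygen (racemic) | COC1=C(C)C(Oc2c(OCOC)c(COCc3ccccc3)c(OCc3ccccc3)c(C(=O)OCC=C)c2C=O)=C(C(=O)OC(C)(C)C)C(C)C1
F6 | step 14 | diaryl ether with aromatic ring A, tert-butyl ester on ring A, MOM on the B2 oxygen | COc1cc(C)c(C(=O)OC(C)(C)C)c(Oc2c(OCOC)c(COCc3ccccc3)c(OCc3ccccc3)c(C(=O)OCC=C)c2C=O)c1C
F7 | step 14 | diaryl ether hydroxy acid (ring A carboxylic acid, B2 phenol) | COc1cc(C)c(C(=O)O)c(Oc2c(O)c(COCc3ccccc3)c(OCc3ccccc3)c(C(=O)OCC=C)c2C=O)c1C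
F8 | step 11 | 7-methoxy-2,2,5,8-tetramethyl-5,6-dihydro-4H-1,3-benzodioxin-4-one (racemic) | COC1=C(C)C2=C(C(=O)OC(C)(C)O2)C(C)C1
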